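**Plan**

- Retrosynthesis: the quinone comes from a p-methoxyphenol by oxidative demethylation and the 7-OH from a benzyl ether; the C3–H stereocentre comes from the C3=C4 olefin of an isoflav-3-ene; ring B is cut at C1′–C2′ and C4′–C5′ into a chromenyl propynoate and 1,3-dimethoxyacetone; ring C comes from a salicylaldehyde and acrolein; the aldehyde comes from syringaldehyde.
- Enabling feature: C2′–C3′–C4′ of ring B carry three contiguous oxygens and are the skeleton of a C2-symmetric 1,3-dimethoxyacetone with two nucleophilic α-carbons. C5′–C6′–C1′ are the β-, α- and carboxyl carbons of a 2-ynoate, a 1,3-dielectrophile already at the arene oxidation level.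
- Forward order: ring A is bought as syringaldehyde, ring C is closed by oxa-Michael/aldol, and ring B is then built in one [3+3] operation. The C3′ phenol is methylated, and the surplus O-methyl at C4′ is lost when PhI(OAc)2 forms the quinone.
- Stereochemistry: the single stereocentre (C3 of the chromane, S) is set by iridium-catalysed asymmetric hydrogenation of the C3=C4 olefin after ring B exists; no basic step follows.

Key step: step 7

Remark: ring B atoms are primed and numbered as in the target quinone (C1′ and C4′ carbonyl, C2′ and C3′ methoxylated, C5′ bearing the chromane, C6′–H); prop-2-enal (5) and 1,3-dimethoxypropan-2-one (10) are taken as catalogue compounds.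

**Route**

Step 1
Reactants: 1 4-hydroxy-3,5-dimethoxybenzaldehyde (syringaldehyde)
Product: 2 2-bromo-4-hydroxy-3,5-dimethoxybenzaldehyde
Conditions: Br2 (1.05 equiv), AcOH, 20 °C
Reagents that add atoms: bromine, BrBr
Why: Electrophilic aromatic bromination; C2 and C6 are the only free positions, are equivalent, and are activated ortho/para by the two methoxy groups, so a single monobromide should form.

Step 2
Reactants: 2 2-bromo-4-hydroxy-3,5-dimethoxybenzaldehyde
Product: 3 2,4-dihydroxy-3,5-dimethoxybenzaldehyde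
Conditions: NaOH (8% aq), Cu powder (cat.), reflux, N2; then aq HCl
Reagents that add atoms: sodium hydroxide, [Na+].[OH-]
Why: Copper-mediated Ullmann-type hydroxylation of an aryl bromide activated by the ortho formyl group, the classical route from bromo-hydroxybenzaldehydes to dihydroxybenzaldehydes; the phenoxide form should protect the aldehyde from Cannizzaro disproportionation.

Step 3
Reactants: 3 2,4-dihydroxy-3,5-dimethoxybenzaldehyde
Product: 4 4-(benzyloxy)-2-hydroxy-3,5-dimethoxybenzaldehyde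
Conditions: BnBr (1.05 equiv), K2CO3 (1.0 equiv), DMF, 20 °C
Reagents that add atoms: benzyl bromide, BrCc1ccccc1
Why: Williamson etherification; the 4-OH para to the formyl group is the more acidic and is not chelated, whereas the 2-OH is hydrogen-bonded to the carbonyl, so mono-benzylation at O4 is expected.

Step 4
Reactants: 4 4-(benzyloxy)-2-hydroxy-3,5-dimethoxybenzaldehyde; 5 prop-2-enal (acrolein)
Product: 6 7-(benzyloxy)-6,8-dimethoxy-2H-chromene-3-carbaldehyde
Conditions: K2CO3, 1,4-dioxane, reflux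
Reagents that add atoms: none
Why: Domino oxa-Michael addition of the phenoxide to acrolein, intramolecular aldol addition to the aryl aldehyde and dehydration, the standard entry to 2H-chromene-3-carbaldehydes from salicylaldehydes.

Step 5
Reactants: 6 7-(benzyloxy)-6,8-dimethoxy-2H-chromene-3-carbaldehyde
Product: 7 7-(benzyloxy)-3-(2,2-dibromoethenyl)-6,8-dimethoxy-2H-chromene
Conditions: CBr4, PPh3, CH2Cl2, 0 °C
Reagents that add atoms: carbon tetrabromide, BrC(Br)(Br)Br
Why: First stage of the Corey–Fuchs sequence (Wittig-type dibromo-olefination of an aldehyde), which runs under neutral conditions that the enal and the benzyl ether tolerate.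

Step 6
Reactants: 7 7-(benzyloxy)-3-(2,2-dibromoethenyl)-6,8-dimethoxy-2H-chromene
Product: 9 methyl 3-[7-(benzyloxy)-6,8-dimethoxy-2H-chromen-3-yl]prop-2-ynoate, via lithium acetylide 8 (not isolated)
Conditions: n-BuLi (2.2 equiv), THF, −78 °C; then ClCO2Me, −78 → 0 °C
Reagents that add atoms: methyl chloroformate, COC(=O)Cl
Why: Second stage of the Corey–Fuchs sequence: bromine–lithium exchange and Fritsch–Buttenberg–Wiechell-type rearrangement give the lithium acetylide, which is C-acylated by the chloroformate to the 2-ynoate.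

Step 7
Reactants: 9 methyl 3-[7-(benzyloxy)-6,8-dimethoxy-2H-chromen-3-yl]prop-2-ynoate; 10 1,3-dimethoxypropan-2-one
Product: 12 5-[7-(benzyloxy)-6,8-dimethoxy-2H-chromen-3-yl]-2,4-dimethoxybenzene-1,3-diol, via conjugate adduct 11 (not isolated)
Conditions: 10 (1.3 equiv), LiN(iPr)2 (1.25 equiv), THF, −78 °C; add 9, −78 → −20 °C; LiN(iPr)2 (2.5 equiv), −78 → 0 °C; aq HCl
Reagents that add atoms: none
Why: Proposed new method: the lithium enolate of the symmetrical ketone 10 should add in conjugate fashion to the sp β-carbon of ynoate 9 (C4′–C5′ bond), proton transfer gives the stabilised dienolate of 11, and a second deprotonation at the remaining CH2OMe carbon (the γ-type carbanion of a vinylogous β-keto ester dianion) should attack the ester carbonyl (C1′–C2′ bond) with loss of methoxide, after which the cyclohexenedione tautomerises irreversibly to resorcinol 12; should ester attack come first, the same dianion closes the ring by 6-endo-dig conjugate addition to the same product. The closest known reactions are the Michael–Dieckmann synthesis of 5-substituted resorcinols from 2-alkynoates and 3-oxoglutarate diesters and the γ-acylation of β-keto ester dianions; new here is an α,α′-dialkoxy ketone without ester activation. Ring B closes in a favoured 6-(enolendo)-exo-trig mode. No stereocentre survives, since the CH(OMe) centre of 11 becomes aromatic. The step needs 1,4- and not 1,6-addition, and C- and not O-acylation (2-pyranone formation): the unhindered sp carbon next to the ester, the low temperature, the hard terminal carbanion of the dianion and the aromatic sink should secure this, and the C2 symmetry of 10 means either α-carbon may start the sequence.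

Step 8
Reactants: 12 5-[7-(benzyloxy)-6,8-dimethoxy-2H-chromen-3-yl]-2,4-dimethoxybenzene-1,3-diol
Product: 13 3-[7-(benzyloxy)-6,8-dimethoxy-2H-chromen-3-yl]-2,6-dimethoxy-5-{[tri(propan-2-yl)silyl]oxy}phenol
Conditions: i-Pr3SiCl (1.05 equiv), imidazole, CH2Cl2, 0 °C
Reagents that add atoms: chlorotri(propan-2-yl)silane, CC(C)[Si](Cl)(C(C)C)C(C)C
Why: Sterically controlled silyl ether formation; the C1′ hydroxyl has one ortho hydrogen whereas the C3′ hydroxyl lies between two methoxy groups, so the bulky silyl chloride should take O1′ only.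

Step 9
Reactants: 13 3-[7-(benzyloxy)-6,8-dimethoxy-2H-chromen-3-yl]-2,6-dimethoxy-5-{[tri(propan-2-yl)silyl]oxy}phenol
Product: 14 {5-[7-(benzyloxy)-6,8-dimethoxy-2H-chromen-3-yl]-2,3,4-trimethoxyphenoxy}tri(propan-2-yl)silane
Conditions: MeI, K2CO3, acetone, 50 °C
Reagents that add atoms: iodomethane, CI
Why: Williamson methylation of the one remaining phenol (C3′), which installs the second methoxy group of the future quinone; the aryl silyl ether should survive carbonate in acetone.

Step 10
Reactants: 14 {5-[7-(benzyloxy)-6,8-dimethoxy-2H-chromen-3-yl]-2,3,4-trimethoxyphenoxy}tri(propan-2-yl)silane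
Product: 15 {5-[(3S)-7-(benzyloxy)-6,8-dimethoxy-3,4-dihydro-2H-chromen-3-yl]-2,3,4-trimethoxyphenoxy}tri(propan-2-yl)silane
Conditions: [Ir(C8H12)(L)][B(C6H3(CF3)2)4] (2 mol %), L = (R)-4-tert-butyl-2-[2-(diphenylphosphanyl)phenyl]-4,5-dihydro-1,3-oxazole, H2 (50 bar), CH2Cl2, 25 °C
Reagents that add atoms: none
Why: Iridium–phosphinooxazoline-catalysed asymmetric hydrogenation of an unfunctionalised trisubstituted cyclic styrene (isoflav-3-ene to isoflavan); the chiral N,P pocket differentiates the olefin faces and sets C3 as S, the ligand antipode being used if the sense of induction proves opposite, and the benzyl and silyl ethers are inert.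

Step 11
Reactants: 15 {5-[(3S)-7-(benzyloxy)-6,8-dimethoxy-3,4-dihydro-2H-chromen-3-yl]-2,3,4-trimethoxyphenoxy}tri(propan-2-yl)silane
Product: 17 5-[(3S)-7-(benzyloxy)-6,8-dimethoxy-3,4-dihydro-2H-chromen-3-yl]-2,3-dimethoxycyclohexa-2,5-diene-1,4-dione, via free phenol 16 (not isolated)
Conditions: Bu4NF, THF, 0 °C; AcOH; then PhI(OAc)2, MeCN/H2O, 0 °C
Reagents that add atoms: water, O
Why: Fluoride desilylation followed by hypervalent-iodine oxidation of a p-methoxyphenol to the p-quinone, in which water attacks C4′ and methanol is lost; ring A carries only ether oxygens at this stage and should not be oxidised.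

Step 12
Reactants: 17 5-[(3S)-7-(benzyloxy)-6,8-dimethoxy-3,4-dihydro-2H-chromen-3-yl]-2,3-dimethoxycyclohexa-2,5-diene-1,4-dione
Product: 19 5-[(3S)-7-hydroxy-6,8-dimethoxy-3,4-dihydro-2H-chromen-3-yl]-2,3-dimethoxycyclohexa-2,5-diene-1,4-dione, via hydroquinone 18 (not isolated)
Conditions: H2 (1 atm), Pd/C (10%), EtOAc, 20 °C; filter; then air (O2), 20 °C
Reagents that add atoms: none
Why: Hydrogenolysis of the benzyl ether with concurrent reduction of the quinone to hydroquinone 18, which air should re-oxidise far more readily than the ring A phenol (hydroquinone autoxidation); no base is present, so C3 should not epimerise.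

**Compound list**

1 | 4-hydroxy-3,5-dimethoxybenzaldehyde (syringaldehyde) | COc1cc(C=O)cc(OC)c1O | starting material
2 | 2-bromo-4-hydroxy-3,5-dimethoxybenzaldehyde | COc1cc(C=O)c(Br)c(OC)c1O | intermediate
3 | 2,4-dihydroxy-3,5-dimethoxybenzaldehyde | COc1cc(C=O)c(O)c(OC)c1O | intermediate
4 | 4-(benzyloxy)-2-hydroxy-3,5-dimethoxybenzaldehyde | COc1cc(C=O)c(O)c(OC)c1OCc1ccccc1 | intermediate
5 | prop-2-enal (acrolein) | C=CC=O | starting material
6 | 7-(benzyloxy)-6,8-dimethoxy-2H-chromene-3-carbaldehyde | COc1cc2C=C(C=O)COc2c(OC)c1OCc1ccccc1 | intermediate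
7 | 7-(benzyloxy)-3-(2,2-dibromoethenyl)-6,8-dimethoxy-2H-chromene | COc1cc2C=C(C=C(Br)Br)COc2c(OC)c1OCc1ccccc1 | intermediate
8 | {[7-(benzyloxy)-6,8-dimethoxy-2H-chromen-3-yl]ethynyl}lithium | [Li]C#CC1=Cc2cc(OC)c(OCc3ccccc3)c(OC)c2OC1 | intermediate
9 | methyl 3-[7-(benzyloxy)-6,8-dimethoxy-2H-chromen-3-yl]prop-2-ynoate | COC(=O)C#CC1=Cc2cc(OC)c(OCc3ccccc3)c(OC)c2OC1 | intermediate
10 | 1,3-dimethoxypropan-2-one | COCC(=O)COC | starting material
11 | methyl (2Z)-3-[7-(benzyloxy)-6,8-dimethoxy-2H-chromen-3-yl]-4,6-dimethoxy-5-oxohex-2-enoate (racemic at C4; lithium dienolate in the flask) | COC(=O)/C=C(/C1=Cc2cc(OC)c(OCc3ccccc3)c(OC)c2OC1)C(OC)C(=O)COC | intermediate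
12 | 5-[7-(benzyloxy)-6,8-dimethoxy-2H-chromen-3-yl]-2,4-dimethoxybenzene-1,3-diol | COc1c(O)cc(C2=Cc3cc(OC)c(OCc4ccccc4)c(OC)c3OC2)c(OC)c1O | intermediate
13 | 3-[7-(benzyloxy)-6,8-dimethoxy-2H-chromen-3-yl]-2,6-dimethoxy-5-{[tri(propan-2-yl)silyl]oxy}phenol | COc1c(O[Si](C(C)C)(C(C)C)C(C)C)cc(C2=Cc3cc(OC)c(OCc4ccccc4)c(OC)c3OC2)c(OC)c1O | intermediate
14 | {5-[7-(benzyloxy)-6,8-dimethoxy-2H-chromen-3-yl]-2,3,4-trimethoxyphenoxy}tri(propan-2-yl)silane | COc1c(O[Si](C(C)C)(C(C)C)C(C)C)cc(C2=Cc3cc(OC)c(OCc4ccccc4)c(OC)c3OC2)c(OC)c1OC | intermediate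
15 | {5-[(3S)-7-(benzyloxy)-6,8-dimethoxy-3,4-dihydro-2H-chromen-3-yl]-2,3,4-trimethoxyphenoxy}tri(propan-2-yl)silane | COc1c(O[Si](C(C)C)(C(C)C)C(C)C)cc([C@H]2COc3c(OC)c(OCc4ccccc4)c(OC)cc3C2)c(OC)c1OC | intermediate
16 | 5-[(3S)-7-(benzyloxy)-6,8-dimethoxy-3,4-dihydro-2H-chromen-3-yl]-2,3,4-trimethoxyphenol | COc1c(O)cc([C@H]2COc3c(OC)c(OCc4ccccc4)c(OC)cc3C2)c(OC)c1OC | intermediate
17 | 5-[(3S)-7-(benzyloxy)-6,8-dimethoxy-3,4-dihydro-2H-chromen-3-yl]-2,3-dimethoxycyclohexa-2,5-diene-1,4-dione | COC1=C(OC)C(=O)C([C@H]2COc3c(OC)c(OCc4ccccc4)c(OC)cc3C2)=CC1=O | intermediate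
18 | 5-[(3S)-7-hydroxy-6,8-dimethoxy-3,4-dihydro-2H-chromen-3-yl]-2,3-dimethoxybenzene-1,4-diol | COc1c(O)cc([C@H]2COc3c(OC)c(O)c(OC)cc3C2)c(O)c1OC | intermediate
19 | 5-[(3S)-7-hydroxy-6,8-dimethoxy-3,4-dihydro-2H-chromen-3-yl]-2,3-dimethoxycyclohexa-2,5-diene-1,4-dione | COC1=C(OC)C(=O)C([C@H]2COc3c(cc(OC)c(O)c3OC)C2)=CC1=O | target

**Step count and risks**

Total steps: 12. Longest linear sequence: 12 (1 → 19; compounds 5 and 10 are bought).

Steps most likely to fail:

1. Step 7 (proposed new method). Ring closure through oxygen (2-pyranone or 4-pyranone formation), or addition of the amide base to the ynoate, may outrun the carbon–carbon ring closure. The fallback uses known chemistry and sets out from dibromoalkene 7. Treatment with n-BuLi gives acetylide 8, which should add to 3,4-dimethoxycyclobut-3-ene-1,2-dione (dimethyl squarate) to give 4-{[7-(benzyloxy)-6,8-dimethoxy-2H-chromen-3-yl]ethynyl}-4-hydroxy-2,3-dimethoxycyclobut-2-en-1-one F1. Thermolysis in p-xylene at 140 °C (Moore rearrangement) should give 5-[7-(benzyloxy)-6,8-dimethoxy-2H-chromen-3-yl]-2,3-dimethoxycyclohexa-2,5-diene-1,4-dione F2. Reduction with Na2S2O4 in EtOAc/H2O should give 5-[7-(benzyloxy)-6,8-dimethoxy-2H-chromen-3-yl]-2,3-dimethoxybenzene-1,4-diol F3. The hydroxyl remote from the chromene should be silylated selectively (i-Pr3SiCl, imidazole) to 6-[7-(benzyloxy)-6,8-dimethoxy-2H-chromen-3-yl]-2,3-dimethoxy-4-{[tri(propan-2-yl)silyl]oxy}phenol F4. Methylation (MeI, K2CO3, acetone) then comes back to the route at 14.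

2. Step 8. The two phenolic hydroxyls may not be discriminated well enough, leading to silylation at the wrong oxygen or at both. The fallback sets out from 12 and moves the discrimination into an ester cleavage. PivCl, Et3N and DMAP should give 5-[7-(benzyloxy)-6,8-dimethoxy-2H-chromen-3-yl]-2,4-dimethoxy-1,3-phenylene bis(2,2-dimethylpropanoate) F5. K2CO3 in MeOH at 0 °C should cleave only the ester that is not flanked by two methoxy groups, giving 3-[7-(benzyloxy)-6,8-dimethoxy-2H-chromen-3-yl]-5-hydroxy-2,6-dimethoxyphenyl 2,2-dimethylpropanoate F6. Silylation of the single free phenol (i-Pr3SiCl, imidazole) should give 3-[7-(benzyloxy)-6,8-dimethoxy-2H-chromen-3-yl]-2,6-dimethoxy-5-{[tri(propan-2-yl)silyl]oxy}phenyl 2,2-dimethylpropanoate F7. Reductive removal of the remaining pivalate with i-Bu2AlH at −78 °C comes back to the route at 13.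

3. Step 10. The ortho-substituted, trisubstituted olefin may give low conversion or poor facial selectivity. The fallback sets out from 14 and replaces asymmetric catalysis by resolution. Hydrogenation with the achiral catalyst [Ir(C8H12)(PCy3)(C5H5N)]PF6 (H2, CH2Cl2) should give racemic {5-[7-(benzyloxy)-6,8-dimethoxy-3,4-dihydro-2H-chromen-3-yl]-2,3,4-trimethoxyphenoxy}tri(propan-2-yl)silane F8. Preparative chromatography on a chiral stationary phase should separate it into 15, where the route is rejoined, and the unwanted {5-[(3R)-7-(benzyloxy)-6,8-dimethoxy-3,4-dihydro-2H-chromen-3-yl]-2,3,4-trimethoxyphenoxy}tri(propan-2-yl)silane F9.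

**Further compounds**

F1 | step 7 | 4-{[7-(benzyloxy)-6,8-dimethoxy-2H-chromen-3-yl]ethynyl}-4-hydroxy-2,3-dimethoxycyclobut-2-en-1-one (racemic) | COC1=C(OC)C(O)(C#CC2=Cc3cc(OC)c(OCc4ccccc4)c(OC)c3OC2)C1=O
F2 | step 7 | 5-[7-(benzyloxy)-6,8-dimethoxy-2H-chromen-3-yl]-2,3-dimethoxycyclohexa-2,5-diene-1,4-dione | COC1=C(OC)C(=O)C(C2=Cc3cc(OC)c(OCc4ccccc4)c(OC)c3OC2)=CC1=O
F3 | step 7 | 5-[7-(benzyloxy)-6,8-dimethoxy-2H-chromen-3-yl]-2,3-dimethoxybenzene-1,4-diol | COc1c(O)cc(C2=Cc3cc(OC)c(OCc4ccccc4)c(OC)c3OC2)c(O)c1OC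
F4 | step 7 | 6-[7-(benzyloxy)-6,8-dimethoxy-2H-chromen-3-yl]-2,3-dimethoxy-4-{[tri(propan-2-yl)silyl]oxy}phenol | COc1c(O[Si](C(C)C)(C(C)C)C(C)C)cc(C2=Cc3cc(OC)c(OCc4ccccc4)c(OC)c3OC2)c(O)c1OC
F5 | step 8 | 5-[7-(benzyloxy)-6,8-dimethoxy-2H-chromen-3-yl]-2,4-dimethoxy-1,3-phenylene bis(2,2-dimethylpropanoate) | COc1c(OC(=O)C(C)(C)C)cc(C2=Cc3cc(OC)c(OCc4ccccc4)c(OC)c3OC2)c(OC)c1OC(=O)C(C)(C)C
F6 | step 8 | 3-[7-(benzyloxy)-6,8-dimethoxy-2H-chromen-3-yl]-5-hydroxy-2,6-dimethoxyphenyl 2,2-dimethylpropanoate | COc1c(O)cc(C2=Cc3cc(OC)c(OCc4ccccc4)c(OC)c3OC2)c(OC)c1OC(=O)C(C)(C)C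
F7 | step 8 | 3-[7-(benzyloxy)-6,8-dimethoxy-2H-chromen-3-yl]-2,6-dimethoxy-5-{[tri(propan-2-yl)silyl]oxy}phenyl 2,2-dimethylpropanoate | COc1c(O[Si](C(C)C)(C(C)C)C(C)C)cc(C2=Cc3cc(OC)c(OCc4ccccc4)c(OC)c3OC2)c(OC)c1OC(=O)C(C)(C)C
F8 | step 10 | {5-[7-(benzyloxy)-6,8-dimethoxy-3,4-dihydro-2H-chromen-3-yl]-2,3,4-trimethoxyphenoxy}tri(propan-2-yl)silane (racemic) | COc1c(O[Si](C(C)C)(C(C)C)C(C)C)cc(C2COc3c(OC)c(OCc4ccccc4)c(OC)cc3C2)c(OC)c1OC
F9 | step 10 | {5-[(3R)-7-(benzyloxy)-6,8-dimethoxy-3,4-dihydro-2H-chromen-3-yl]-2,3,4-trimethoxyphenoxy}tri(propan-2-yl)silane | COc1c(O[Si](C(C)C)(C(C)C)C(C)C)cc([C@@H]2COc3c(OC)c(OCc4ccccc4)c(OC)cc3C2)c(OC)c1OC
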